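**Retrosynthetic overview**

1. Target 10 is traced back to 6-bromo-1H-indole 8 by removing the two pyrrole-ring bromines (C3 first, then C2), which are installed last by electrophilic bromination.
2. 8 is disconnected at C2–C3. The strategy rests on C2 and C3 of the pyrrole ring carrying only bromine and no carbon substituent, so C3 can come from an ortho methyl carbon and C2 from an isocyanide carbon, with the C6 bromine already para to that methyl group.
3. The isocyanide 4 comes from formamide 3, made from 5-bromo-2-methylaniline 1 and formic acid 2.
4. Ring order: the benzene ring is bought with its bromine in place. The pyrrole ring is the only ring formed, in step 3. The target is achiral.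

Key step: step 3

**Route**

Step 1
Reactants: 1 5-bromo-2-methylaniline; 2 formic acid
Product: 3 N-(5-bromo-2-methylphenyl)formamide
Conditions: HCO2H (98%, 3 equiv), toluene, reflux, Dean–Stark trap
Reagents that add atoms: formic acid, OC=O
Why: N-formylation of a primary aniline by condensation with formic acid is driven to completion by azeotropic removal of water, and the aryl bromide and methyl group are inert.

Step 2
Reactants: 3 N-(5-bromo-2-methylphenyl)formamide
Product: 4 4-bromo-2-isocyano-1-methylbenzene
Conditions: POCl3 (1.1 equiv), Et3N (3 equiv), CH2Cl2, −10 to 0 °C; cold aq. Na2CO3 work-up; used promptly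
Reagents that add atoms: none
Why: Ugi-type dehydration of an N-aryl formamide, in which O-phosphorylation is followed by base-induced alpha-elimination to the isocyanide, and the basic work-up prevents acid-catalysed rehydration.

Step 3
Reactants: 4 4-bromo-2-isocyano-1-methylbenzene
Product: 8 6-bromo-1H-indole, via (4-bromo-2-isocyanophenyl)methyllithium 5 (not isolated), via (6-bromo-3H-indol-2-yl)lithium 6 (not isolated), via lithium 6-bromoindol-1-ide 7 (not isolated)
Conditions: lithium 2,2,6,6-tetramethylpiperidide (2 equiv, preformed from 2,2,6,6-tetramethylpiperidine and n-BuLi in THF at 0 °C), THF, −78 °C, then warm to rt; H2O quench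
Reagents that add atoms: none
Why: The ortho isocyano group acidifies the methyl group, so the hindered amide removes a benzylic proton at −78 °C to give 5; on warming, the carbanion adds to the divalent isocyanide carbon to form the C2–C3 bond as imidoyllithium 6, and a C3-to-C2 proton shift gives the aromatic N-lithioindolide 7, which water protonates to 8. This is the Ito–Saegusa indole synthesis, a known cyclisation of ortho-lithiomethylphenyl isocyanides. The pyrrole ring closes in a 5-endo-dig mode, both atoms of the N≡C unit ending up inside the new five-membered ring. No stereocentre is formed. The step needs benzylic deprotonation to win over bromine–lithium exchange, ortho-metalation next to bromine (aryne formation or halogen migration) and addition of the base to the isocyanide carbon; a non-nucleophilic lithium amide free of residual alkyllithium, low temperature during metalation and dilute conditions should secure this. The 1,2,4-substitution pattern of the arene fixes the bromine at C6, so no 4-bromo isomer can form.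

Step 4
Reactants: 8 6-bromo-1H-indole
Product: 10 2,3,6-tribromo-1H-indole, via 3,6-dibromo-1H-indole 9 (not isolated)
Conditions: NBS (2.05 equiv, added in two portions), silica gel, CH2Cl2, rt, dark, anhydrous; filtration and rapid chromatography
Reagents that add atoms: N-bromosuccinimide, O=C1CCC(=O)N1Br
Why: Electrophilic aromatic bromination of the electron-rich pyrrole ring places the first bromine at C3, the most nucleophilic position, and with C3 blocked the second equivalent delivers bromine to C2; the already brominated benzene ring is far less reactive and should remain untouched under anhydrous conditions.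

**Compound list**

1 | 5-bromo-2-methylaniline | Cc1ccc(Br)cc1N | starting material
2 | formic acid | OC=O | starting material
3 | N-(5-bromo-2-methylphenyl)formamide | Cc1ccc(Br)cc1NC=O | intermediate
4 | 4-bromo-2-isocyano-1-methylbenzene | Cc1ccc(Br)cc1[N+]#[C-] | intermediate
5 | (4-bromo-2-isocyanophenyl)methyllithium | [Li]Cc1ccc(Br)cc1[N+]#[C-] | intermediate
6 | (6-bromo-3H-indol-2-yl)lithium | [Li]C1=Nc2cc(Br)ccc2C1 | intermediate
7 | lithium 6-bromoindol-1-ide | [Li]n1ccc2ccc(Br)cc21 | intermediate
8 | 6-bromo-1H-indole | Brc1ccc2cc[nH]c2c1 | intermediate
9 | 3,6-dibromo-1H-indole | Brc1ccc2c(Br)c[nH]c2c1 | intermediate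
10 | 2,3,6-tribromo-1H-indole | Brc1ccc2c(Br)c(Br)[nH]c2c1 | target

**Step count**

Total steps: 4. Longest linear sequence: 4 steps (1 → 3 → 4 → 8 → 10).

**Steps most likely to fail**

1. Step 3 (key step). The base may metalate the ring next to bromine, leading to aryne formation or halogen migration, or the benzylic anion or the amide may add intermolecularly to the isocyanide carbon and give oligomers instead of ring closure. Fallback: a reductive enamine cyclisation (Leimgruber–Batcho) that sets out from aniline 1 and comes back at indole 8. Oxidation of the amino group of 1 with NaBO3·4H2O in acetic acid at 50–55 °C should give 4-bromo-1-methyl-2-nitrobenzene F1. Condensation of its nitro-activated methyl group with N,N-dimethylformamide dimethyl acetal in DMF at 110 °C should give (E)-2-(4-bromo-2-nitrophenyl)-N,N-dimethylethenamine F2. Reduction of the nitro group with iron powder in acetic acid/ethanol at 80 °C, conditions that spare the aryl bromide, should be followed by cyclisation of the aniline onto the enamine carbon with loss of dimethylamine to give 8.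

2. Step 4. Over-bromination of the benzene ring, diversion of a brominated indolenine intermediate to oxindole-type products by adventitious water, or light- and acid-promoted decomposition of the free N–H dibromopyrrole unit on silica may erode the product. Fallback: stepwise, position-controlled halogenation on an N-protected indole, setting out from 8 and coming back at 10. Treatment of 8 with Boc2O and catalytic DMAP in MeCN should give tert-butyl 6-bromo-1H-indole-1-carboxylate F3. Deprotonation at C2, the most acidic C–H of an N-Boc indole, with LDA in THF at −78 °C, followed by quenching with 1,2-dibromo-1,1,2,2-tetrachloroethane, should give tert-butyl 2,6-dibromo-1H-indole-1-carboxylate F4. Bromination at the remaining C3 position with NBS (1 equiv) in DMF at rt should give tert-butyl 2,3,6-tribromo-1H-indole-1-carboxylate F5. Mild methanolysis of the carbamate with K2CO3 in MeOH at rt should then release 10 without exposure to acid.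

3. Step 2. Incomplete dehydration, acid-catalysed rehydration of the isocyanide to the formamide during work-up, or polymerisation on concentration may lower the supply of 4. Fallback: the Hofmann carbylamine reaction under phase transfer, setting out from aniline 1 and coming back directly at isocyanide 4. Aniline 1 is treated with CHCl3 and 50% aq. NaOH in CH2Cl2 with benzyltriethylammonium chloride at reflux; dichlorocarbene generated in the organic phase adds to the amine nitrogen and twofold loss of HCl gives 4. This bypasses formamide 3 and avoids any acidic phosphorus reagent; no new isolable compound is formed.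

**Further compounds**

F1 | step 3 | 4-bromo-1-methyl-2-nitrobenzene | Cc1ccc(Br)cc1[N+](=O)[O-]
F2 | step 3 | (E)-2-(4-bromo-2-nitrophenyl)-N,N-dimethylethenamine | CN(C)/C=C/c1ccc(Br)cc1[N+](=O)[O-]
F3 | step 4 | tert-butyl 6-bromo-1H-indole-1-carboxylate | CC(C)(C)OC(=O)n1ccc2ccc(Br)cc21
F4 | step 4 | tert-butyl 2,6-dibromo-1H-indole-1-carboxylate | CC(C)(C)OC(=O)n1c(Br)cc2ccc(Br)cc21
F5 | step 4 | tert-butyl 2,3,6-tribromo-1H-indole-1-carboxylate | CC(C)(C)OC(=O)n1c(Br)c(Br)c2ccc(Br)cc21
F0 | step 2 | none | none
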